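Q.Z and X.Z come from one intermediate, Z, which forms reversibly from the substrate E. Q, fed at a steady rate, traps Z, and so does X, which dissolves from solid L.

E 0.10 M; Q 0.200 M (fed, over 12 h); L 0.250 M; time 15 d

* at 15 d, what has stopped the reaction, if anything has (for what has run out or reacted, a solid counts together with what of it has only dissolved) (it is still moving / all of E has reacted / Q has run out first / forward and back rates have come level / X has run out first)
* how much of the E has reacted by 15 d
* how much Q.Z there is at 15 d, in percent of the E charged
* how much X.Z there is at 15 d, in percent of the E charged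

The half-life of E by its forward step, 0.17 d, is shorter than the run, so I expect E to be used up, and the question is how Z is shared.

The zero of my scale is the even split. With X at its solubility 7.8 mM, the traps tie at the tie concentration Q_t, 71 M⁻¹ min⁻¹ times that solubility over 80 M⁻¹ min⁻¹, which is 6.92 mM. The X share (a selectivity) is s = Q_t/(Q_t + [Q]), half at the tie.

I reckon this flask in spans, letting E fall at 0.0028 min⁻¹ and leaving out the way back and E.Z. Q at a span's end is what was fed, less the Z formed, plus the X.Z so far: each Z taken by X spares a Q. Each span uses its end share; in the first row Q and s are solved together.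

| Span ends | Z formed | Q at end | s | X.Z gained |
|---|---|---|---|---|
| 3.00 h | 39.6 mM | 20.4 mM | 25.3% | 10.0 mM |
| 6.00 h | 23.9 mM | 46.5 mM | 13.0% | 3.10 mM |
| 12 h | 23.2 mM | 126 mM | 5.19% | 1.20 mM |
| 15 d | 13.3 mM | 114 mM | 5.71% | 0.760 mM |

The first row ends with Q at 2.95 Q_t and yields 66.4% of my X.Z. The second ends with Q at 6.72 Q_t, so s is lower than before. The last two rows add 1.96 mM. The sum is 15.1% of the E charged. The first row is the weak one: X starts at nothing, yet I set it at solubility, and the end share is the lowest of that span. These errors oppose, and I cannot size them.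

The forecast gives all of E has reacted, 100% reacted, Q.Z 83% and X.Z 15%, noting “so Q builds faster”.

The simulation gives all of E has reacted, 100% reacted, Q.Z 83.2% and X.Z 14.9%.

    E ⇌ Z (K1 = 0.21, k1 = 0.0028 min⁻¹)
    E + Z → E.Z (k2 = 0.17 M⁻¹ min⁻¹)
    Q + Z → Q.Z (k3 = 80 M⁻¹ min⁻¹)
    X + Z → X.Z (k4 = 71 M⁻¹ min⁻¹)
    L ⇌ X, rate k5*(cs5 - [X]) while solid is left; crystals form when [X] > cs5 (cs5 = 7.8 mM, k5 = 0.017 min⁻¹)

The neighbouring flask takes 0.34 M of Q over the same 12 h. In the same rows its Q reaches 50.2 mM in the first span, 7.25 Q_t. The gains are 4.80 mM, 1.40 mM, 0.602 mM and 0.363 mM, which make X.Z 7.16% of the E charged. The simulation of that flask gives X.Z 8.52%, and Q.Z 90.4%.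

(Its constants come from no measurement; the run is a simulation.)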